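Ring B is a 2,4-dihydroxy-6-propylbenzoic acid whose C3, between the two hydroxyls, carries the ring A aroyloxy group; this 2,3,4-trioxygenated pattern is exploited by cutting the C1–C6 and C2–C3 bonds. A Michael–Claisen annulation of dibenzyl malonate (C1, C2, carboxyl) with an α′-aroyloxy enone (C3–C6, propyl) closes ring B in one operation with all three oxygens and the depside ester in place. The precursor, (E)-2-oxohept-3-en-1-yl 2,4-dimethoxy-6-pentylbenzoate, comes from O-alkylation of the ring A carboxylate with a chloro enone; DDQ dehydrogenation and benzyl hydrogenolysis then deliver the target.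

Key step: step 7

Remark: the target contains no stereogenic element and is achiral, so no enantiocontrol is needed; the two stereocentres formed in step 7 are racemic and are removed in step 8.

Step 1
Reactants: 1 olivetol
Product: 2 1,3-dimethoxy-5-pentylbenzene
Conditions: MeI, K2CO3, acetone, reflux
Reagents that add atoms: iodomethane, CI
Why: Williamson ether synthesis on both phenols is routine and nothing else in the molecule can react.

Step 2
Reactants: 2 1,3-dimethoxy-5-pentylbenzene
Product: 4 2,4-dimethoxy-6-pentylbenzaldehyde, via aryl iminium chloride 3 (not isolated)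
Conditions: POCl3, DMF, 0 → 70 °C; then aq. NaOAc
Reagents that add atoms: N,N-dimethylformamide, CN(C)C=O; water, O
Why: Vilsmeier–Haack formylation of 5-alkylresorcinol dimethyl ethers should occur para to one methoxy group (C4, not C2 between the two methoxy groups), and aqueous acetate hydrolyses the iminium salt to the aldehyde.

Step 3
Reactants: 4 2,4-dimethoxy-6-pentylbenzaldehyde
Product: 5 2,4-dimethoxy-6-pentylbenzoic acid
Conditions: NaClO2, NaH2PO4, 2-methylbut-2-ene, t-BuOH/H2O, rt
Reagents that add atoms: sodium chlorite, [Na+].[O-]Cl=O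
Why: Pinnick oxidation should convert the hindered, electron-rich aldehyde into the acid, with 2-methylbut-2-ene trapping the hypochlorous acid that could otherwise chlorinate the ring.

Step 4
Reactants: 6 1,3-dichloroacetone
Product: 8 1-chloro-3-(triphenyl-λ5-phosphanylidene)propan-2-one, via phosphonium chloride 7 (not isolated)
Conditions: PPh3 (1.0 equiv), THF, reflux; solvent exchange; Na2CO3, MeOH/H2O, rt
Reagents that add atoms: triphenylphosphine, c1ccc(cc1)P(c1ccccc1)c1ccccc1
Why: SN2 quaternisation of the phosphine by one α-chloro ketone terminus should stop at the sparingly soluble mono-salt, and carbonate deprotonation gives the stabilised keto ylide.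

Step 5
Reactants: 8 1-chloro-3-(triphenyl-λ5-phosphanylidene)propan-2-one; 9 butanal
Product: 10 (E)-1-chlorohept-3-en-2-one
Conditions: butanal (2 equiv), THF, reflux
Reagents that add atoms: none
Why: Wittig olefination with a stabilised keto ylide should give the E-enone and tolerates the chloromethyl group.

Step 6
Reactants: 5 2,4-dimethoxy-6-pentylbenzoic acid; 10 (E)-1-chlorohept-3-en-2-one
Product: 11 (E)-2-oxohept-3-en-1-yl 2,4-dimethoxy-6-pentylbenzoate
Conditions: KHCO3 (1.1 equiv), NaI (cat.), DMF, rt
Reagents that add atoms: none
Why: Iodide-assisted SN2 O-alkylation of the carboxylate by an α-chloro ketone (phenacyl-ester type esterification) forms the ester at the alkyl carbon, so the shielded aroyl carbonyl is never attacked, and hydrogencarbonate is too weak a base to enolise the enone.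

Step 7
Reactants: 11 (E)-2-oxohept-3-en-1-yl 2,4-dimethoxy-6-pentylbenzoate; 12 dibenzyl malonate (1.1 equiv)
Product: 14 benzyl rac-(1S,6R)-3-(2,4-dimethoxy-6-pentylbenzoyloxy)-4-hydroxy-2-oxo-6-propylcyclohex-3-ene-1-carboxylate, via Michael adduct 13 (not isolated)
Conditions: KOtBu (1.05 equiv), THF, 0 → 50 °C; then 1 M HCl, 0 °C
Reagents that add atoms: none
Why: Proposed new method: the potassium malonate should add conjugately to C4 of the enone (ring B C1–C6 bond), and after proton transfer the ketone enolate at the aroyloxy-bearing methylene should attack one benzyl ester carbonyl (ring B C2–C3 bond) with loss of benzyloxide, which at once deprotonates the 2-acyloxy-1,3-dione and makes the sequence irreversible. The closest known reaction type is the Michael–Claisen (Michael–Dieckmann) annulation of malonates with alkyl vinyl ketones such as non-3-en-2-one to 6-alkyl-2,4-dioxocyclohexanecarboxylates, which has not been run on an α′-acyloxy enone. Ring B closes in a 6-(enolendo)-exo-trig mode. C6 is formed in the intermolecular Michael step without control (racemic), and C1, which stays acidic between ester and ketone, should equilibrate to place the ester trans to the propyl group; both centres vanish on aromatisation. The step needs C-acylation by the acyloxymethylene enolate in preference to 1,2-O→C aroyl shift, aroyl transfer to a neighbouring enolate oxygen or alkoxide cleavage of the depside ester: the other enolisable side of the ketone could only close a four-membered ring, and the aroyl carbonyl flanked by 2-methoxy and 6-pentyl groups is shielded from nucleophiles. The resting state as the stabilised 1,3-dionate should also hold the aroyl group on the central oxygen.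

Step 8
Reactants: 14 benzyl rac-(1S,6R)-3-(2,4-dimethoxy-6-pentylbenzoyloxy)-4-hydroxy-2-oxo-6-propylcyclohex-3-ene-1-carboxylate
Product: 15 benzyl 3-(2,4-dimethoxy-6-pentylbenzoyloxy)-2,4-dihydroxy-6-propylbenzoate
Conditions: DDQ (1.2 equiv), 1,4-dioxane, 80 °C
Reagents that add atoms: none
Why: DDQ dehydrogenation of a cyclohexane-1,3-dione to a resorcinol should proceed by hydride abstraction from the tertiary, enol-allylic C6–H and tautomerisation, driven by aromatisation, under non-basic conditions that give no opening for aroyl migration.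

Step 9
Reactants: 15 benzyl 3-(2,4-dimethoxy-6-pentylbenzoyloxy)-2,4-dihydroxy-6-propylbenzoate
Product: 16 3-(2,4-dimethoxy-6-pentylbenzoyloxy)-2,4-dihydroxy-6-propylbenzoic acid
Conditions: H2 (1 atm), 10% Pd/C, EtOAc, rt; concentrate below 30 °C
Reagents that add atoms: none
Why: Catalytic hydrogenolysis of the benzyl ester is neutral and run at room temperature, so the aryl ester, both arenes and the decarboxylation-prone β-resorcylic acid should survive.

Compound list

1 | olivetol (5-pentylbenzene-1,3-diol) | CCCCCc1cc(O)cc(O)c1 | starting material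
2 | 1,3-dimethoxy-5-pentylbenzene | CCCCCc1cc(OC)cc(OC)c1 | intermediate
3 | (2,4-dimethoxy-6-pentylbenzylidene)dimethyliminium chloride (not isolated) | CCCCCc1cc(OC)cc(OC)c1C=[N+](C)C.[Cl-] | intermediate
4 | 2,4-dimethoxy-6-pentylbenzaldehyde | CCCCCc1cc(OC)cc(OC)c1C=O | intermediate
5 | 2,4-dimethoxy-6-pentylbenzoic acid | CCCCCc1cc(OC)cc(OC)c1C(=O)O | intermediate
6 | 1,3-dichloroacetone | ClCC(=O)CCl | starting material
7 | (3-chloro-2-oxopropyl)triphenylphosphonium chloride (not isolated) | [Cl-].ClCC(=O)C[P+](c1ccccc1)(c1ccccc1)c1ccccc1 | intermediate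
8 | 1-chloro-3-(triphenyl-λ5-phosphanylidene)propan-2-one | ClCC(=O)C=P(c1ccccc1)(c1ccccc1)c1ccccc1 | intermediate
9 | butanal | CCCC=O | starting material
10 | (E)-1-chlorohept-3-en-2-one | CCC/C=C/C(=O)CCl | intermediate
11 | (E)-2-oxohept-3-en-1-yl 2,4-dimethoxy-6-pentylbenzoate | CCCCCc1cc(OC)cc(OC)c1C(=O)OCC(=O)/C=C/CCC | intermediate
12 | dibenzyl malonate | O=C(CC(=O)OCc1ccccc1)OCc1ccccc1 | starting material
13 | dibenzyl 2-[1-(2,4-dimethoxy-6-pentylbenzoyloxy)-2-oxoheptan-4-yl]malonate (racemic, not isolated) | CCCCCc1cc(OC)cc(OC)c1C(=O)OCC(=O)CC(CCC)C(C(=O)OCc1ccccc1)C(=O)OCc1ccccc1 | intermediate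
14 | benzyl rac-(1S,6R)-3-(2,4-dimethoxy-6-pentylbenzoyloxy)-4-hydroxy-2-oxo-6-propylcyclohex-3-ene-1-carboxylate (1,6-trans, enol form, racemate, one enantiomer drawn) | CCCCCc1cc(OC)cc(OC)c1C(=O)OC1=C(O)C[C@@H](CCC)[C@H](C(=O)OCc2ccccc2)C1=O | intermediate
15 | benzyl 3-(2,4-dimethoxy-6-pentylbenzoyloxy)-2,4-dihydroxy-6-propylbenzoate | CCCCCc1cc(OC)cc(OC)c1C(=O)Oc1c(O)cc(CCC)c(C(=O)OCc2ccccc2)c1O | intermediate
16 | 3-(2,4-dimethoxy-6-pentylbenzoyloxy)-2,4-dihydroxy-6-propylbenzoic acid (achiral) | CCCCCc1cc(OC)cc(OC)c1C(=O)Oc1c(O)cc(CCC)c(C(=O)O)c1O | target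

Total step count: 9
Longest linear sequence: 7 steps (steps 1, 2, 3, 6, 7, 8, 9)

Steps most likely to fail

Step 7. The acyloxymethylene enolate may undergo 1,2-aroyl shift from oxygen to carbon instead of ring closure. The sequence may also stall at the Michael adduct, or liberated benzyloxide may cleave the depside ester. The fallback sets out from 12 and 5 and comes back to the route at 14, using only known reaction types. Commercial (E)-hept-3-en-2-one (CCC/C=C/C(C)=O) and dibenzyl malonate 12 would be annulated in the established way (KOtBu, THF, then acid) to benzyl rac-trans-4-hydroxy-2-oxo-6-propylcyclohex-3-ene-1-carboxylate F1. Regitz diazo transfer at the C3 methylene between the two ketones (p-acetamidobenzenesulfonyl azide, Et3N, MeCN) would give benzyl rac-trans-3-diazo-2,4-dioxo-6-propylcyclohexane-1-carboxylate F2. Rh2(OAc)4-catalysed insertion of the carbenoid into the O–H bond of acid 5 (CH2Cl2, rt) would then place the aroyloxy group on C3 and, after enolisation, give 14.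

Step 8. Hydride abstraction from the strongly hydrogen-bonded, electron-poor enol may be slow, and C–C or C–O addition of the enol to the quinone may compete. The fallback sets out from 14 and comes back at 15. Double O-silylation (TMSOTf, Et3N, CH2Cl2, 0 °C) would give benzyl 3-(2,4-dimethoxy-6-pentylbenzoyloxy)-6-propyl-2,4-bis(trimethylsilyloxy)cyclohexa-1,3-diene-1-carboxylate F3. Saegusa–Ito oxidation (Pd(OAc)2, MeCN, rt) should palladate C1, eliminate the C6 hydride and, after tautomerisation and a dilute citric acid work-up that cleaves the silyl ethers, give 15.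

Step 6. The chloro enone may be lost by base-induced self-condensation, by conjugate addition or through its volatility before the carboxylate has alkylated it. The fallback sets out from 5 and 8 and comes back at 11 by reversing the order of the two bond formations. The carboxylate of 5 would displace chloride from ylide 8 (KHCO3, NaI cat., DMF, 50 °C) to give 2-oxo-3-(triphenyl-λ5-phosphanylidene)propyl 2,4-dimethoxy-6-pentylbenzoate F4. Wittig reaction of this stabilised ylide with butanal 9 (toluene, 80 °C) would then give 11.

Further compounds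

F1 | step 7 | benzyl rac-(1S,6R)-4-hydroxy-2-oxo-6-propylcyclohex-3-ene-1-carboxylate (trans) | C1=C(O)C[C@@H](CCC)[C@H](C(=O)OCc2ccccc2)C1=O
F2 | step 7 | benzyl rac-(1S,6R)-3-diazo-2,4-dioxo-6-propylcyclohexane-1-carboxylate (trans) | [N-]=[N+]=C1C(=O)C[C@@H](CCC)[C@H](C(=O)OCc2ccccc2)C1=O
F3 | step 8 | benzyl 3-(2,4-dimethoxy-6-pentylbenzoyloxy)-6-propyl-2,4-bis(trimethylsilyloxy)cyclohexa-1,3-diene-1-carboxylate (racemic) | CCCCCc1cc(OC)cc(OC)c1C(=O)OC1=C(O[Si](C)(C)C)CC(CCC)C(C(=O)OCc2ccccc2)=C1O[Si](C)(C)C
F4 | step 6 | 2-oxo-3-(triphenyl-λ5-phosphanylidene)propyl 2,4-dimethoxy-6-pentylbenzoate | CCCCCc1cc(OC)cc(OC)c1C(=O)OCC(=O)C=P(c1ccccc1)(c1ccccc1)c1ccccc1
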